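Retrosynthesis: once the 4'-O-benzyl protecting group is set aside, ring C is cut in one stroke at C4a–C4, C4–C3 and O1–C2. This leaves an aryl iodide (ring A), carbon monoxide (C4 and its oxygen) and an arylacetylene (C3, C2 and ring B).
Enabling feature: C4a of ring A lies between two oxygen-bearing carbons, C5 (OH) and C8a (O1), with the 7-OMe para to it. Ring A is therefore a mirror-symmetric 2-iodo-5-methoxyresorcinol, in which either hydroxyl can become O1 of the 4-pyranone while the other stays as the 5-OH.
Forward, ring A: 5-methoxyresorcinol is MOM-protected, lithiated and iodinated between the two acetals, then unmasked without Brønsted acid. Ring B: syringaldehyde is benzylated, brominated, methoxylated and homologated to the terminal alkyne.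
Ring order: A and B are bought as arenes. Ring C is the only ring built and closes in the same Pd/CO operation that joins the two halves; hydrogenolysis then frees the 4'-OH.
Stereochemistry: none to create, because the flavone has no stereocentre and no hindered axis.

Key step: step 8

Remark on the chemistry: the target is achiral (no stereocentre, no stereogenic double bond, and a C2–C1' bond with only one ortho substituent), so "single enantiomer" reduces to the one constitution drawn.

Step 1
Reactants: 1 5-methoxyresorcinol (5-methoxybenzene-1,3-diol)
Product: 2 1-methoxy-3,5-bis(methoxymethoxy)benzene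
Conditions: NaH, MOMCl, DMF, 0 °C to rt
Reagents that add atoms: chloromethyl methyl ether (MOMCl), COCCl
Why: Williamson-type O-alkylation of the bis-phenoxide with the hard electrophile MOMCl is the standard acetal protection of resorcinols and installs the two groups that will steer the metalation.

Step 2
Reactants: 2 1-methoxy-3,5-bis(methoxymethoxy)benzene
Product: 4 2-iodo-5-methoxy-1,3-bis(methoxymethoxy)benzene, via aryllithium 3 (not isolated)
Conditions: n-BuLi, Et2O, 0 °C to rt; then I2 (THF), −78 °C to rt
Reagents that add atoms: iodine, II (n-butyllithium, [Li]CCCC, supplies only the lithium of 3)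
Why: In this directed ortho-metalation the ring CH between the two OMOM groups is acidified by both, and its lithio derivative 3 is chelated by both acetal side chains, which are stronger directors than the lone OMe in a weakly coordinating solvent, so iodinolysis of the C–Li bond should place iodine at that carbon.

Step 3
Reactants: 4 2-iodo-5-methoxy-1,3-bis(methoxymethoxy)benzene
Product: 6 2-iodo-5-methoxybenzene-1,3-diol, via bis(trimethylsilyl) ether 5 (not isolated)
Conditions: TMSOTf, 2,2'-bipyridyl, MeCN, 0 °C to rt; then H2O, rt; used at once
Reagents that add atoms: trimethylsilyl trifluoromethanesulfonate, C[Si](C)(C)OS(=O)(=O)C(F)(F)F (its Me3Si groups sit in 5 only and are gone in 6)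
Why: The silyl triflate–bipyridyl acetal cleavage turns aryl MOM ethers into aryl TMS ethers under buffered, nearly neutral conditions and water then breaks the O–Si bonds, which avoids the strong acid and halide that would cause ipso-protonation and loss or migration of iodine on this phloroglucinol-type ring.

Step 4
Reactants: 7 syringaldehyde (4-hydroxy-3,5-dimethoxybenzaldehyde)
Product: 8 4-(benzyloxy)-3,5-dimethoxybenzaldehyde
Conditions: BnBr, K2CO3, DMF, 60 °C
Reagents that add atoms: benzyl bromide, BrCc1ccccc1
Why: This Williamson ether synthesis works on a phenol made acidic by the para formyl group, and although the phenol is flanked by two OMe groups it is routinely benzylated in a polar aprotic solvent.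

Step 5
Reactants: 8 4-(benzyloxy)-3,5-dimethoxybenzaldehyde
Product: 9 4-(benzyloxy)-2-bromo-3,5-dimethoxybenzaldehyde
Conditions: NBS (1.0 equiv), MeCN, rt, dark
Reagents that add atoms: N-bromosuccinimide, O=C1CCC(=O)N1Br
Why: In this electrophilic aromatic bromination the two free ring positions are equivalent, each ortho to one OMe and para to the other, so one equivalent of NBS under ionic conditions should give a single monobromide, as is known for 3,4,5-trialkoxybenzaldehydes, while the unactivated benzyl ring and its CH2 stay untouched.

Step 6
Reactants: 9 4-(benzyloxy)-2-bromo-3,5-dimethoxybenzaldehyde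
Product: 10 4-(benzyloxy)-2,3,5-trimethoxybenzaldehyde
Conditions: NaOMe, CuBr (10 mol %), EtOAc (cat), MeOH–DMF, 100 °C
Reagents that add atoms: sodium methoxide, [Na+].[O-]C
Why: This Ullmann-type copper-catalysed methoxylation of an aryl bromide is assisted by the ortho formyl group, which binds copper and lowers the electron density of the ring, and it is tolerated by the benzyl ether and by the non-enolisable aldehyde, which is reversibly masked as its hemiacetal alkoxide.

Step 7
Reactants: 10 4-(benzyloxy)-2,3,5-trimethoxybenzaldehyde; 11 dimethyl (1-diazo-2-oxopropyl)phosphonate (Ohira–Bestmann reagent)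
Product: 12 4-(benzyloxy)-1-ethynyl-2,3,5-trimethoxybenzene
Conditions: 11, K2CO3, MeOH, 0 °C to rt
Reagents that add atoms: Ohira–Bestmann reagent 11, CC(=O)C(=[N+]=[N-])P(=O)(OC)OC (its diazo carbon becomes the terminal alkyne carbon)
Why: In the Ohira–Bestmann variant of the Seyferth–Gilbert homologation, methanolysis of 11 frees the diazomethylphosphonate anion, which olefinates the aldehyde in Horner–Wadsworth–Emmons fashion, and loss of N2 with a 1,2-shift then gives the terminal alkyne under conditions mild enough for all the ethers.

Step 8
Reactants: 6 2-iodo-5-methoxybenzene-1,3-diol; 12 4-(benzyloxy)-1-ethynyl-2,3,5-trimethoxybenzene; 13 carbon monoxide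
Product: 16 2-[4-(benzyloxy)-2,3,5-trimethoxyphenyl]-5-hydroxy-7-methoxy-4H-chromen-4-one, via ynone 14 (not isolated), via enaminone 15 (not isolated)
Conditions: PdCl2(dppf) (5 mol %), CO (10 bar), Et2NH, 90 °C, no copper salt
Reagents that add atoms: carbon monoxide 13, [C-]#[O+] (diethylamine, CCNCC, enters 15 and leaves again)
Why: Pd(0) inserts into the C–I bond of 6, CO migrates into the crowded aryl–Pd bond, and the aroyl–Pd(II) species takes up the amine-deprotonated alkyne 12 and reductively eliminates ynone 14, which makes C4a–C4 and C4–C3. Diethylamine then adds to the β-carbon of 14 to give the push–pull enaminone 15, and a flanking phenol attacks that same carbon and expels the amine, which makes O1–C2. The closest known reaction type is the copper-free carbonylative Sonogashira coupling and annulation of o-iodophenols with terminal arylacetylenes in a secondary amine, an established flavone synthesis. Ring C is the only ring closed, in a 6-endo mode (6-endo-trig addition–elimination on 15, the same outcome as a 6-endo-dig oxa-Michael addition on 14), and no stereocentre is created. The step needs carbonylation over direct alkynylation (the route to a 2-arylbenzofuran), acetylide capture over aminolysis of the aroyl–Pd to a diethylamide, and 6-endo over 5-exo closure (aurone); the two ortho oxygens should speed CO insertion relative to alkyne transfer and shield the acyl carbon from the bulky amine, the absence of copper and the CO overpressure reinforce this, and the enaminone confines the electrophilic site to C2. The mirror symmetry of 6 makes its two hydroxyls equivalent, so only one regioisomer can form and the spectator hydroxyl ends as the chelated 5-OH without protection.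

Step 9
Reactants: 16 2-[4-(benzyloxy)-2,3,5-trimethoxyphenyl]-5-hydroxy-7-methoxy-4H-chromen-4-one
Product: 17 5-hydroxy-2-(4-hydroxy-2,3,5-trimethoxyphenyl)-7-methoxy-4H-chromen-4-one (5,4'-dihydroxy-7,2',3',5'-tetramethoxyflavone, the target)
Conditions: H2 (1 atm), 10% Pd/C, EtOAc–MeOH, rt, stopped when 16 is consumed
Reagents that add atoms: none
Why: Catalytic hydrogenolysis of the benzylic C–O bond is much faster at ambient pressure than saturation of the vinylogous-ester C2–C3 double bond of a flavone, and the aryl methyl ethers, the chelated 5-OH and the carbonyl are inert.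

Compound list
1 | 5-methoxyresorcinol | COc1cc(O)cc(O)c1 | starting material
2 | 1-methoxy-3,5-bis(methoxymethoxy)benzene | COCOc1cc(OC)cc(OCOC)c1 | intermediate
3 | [4-methoxy-2,6-bis(methoxymethoxy)phenyl]lithium (formed in the flask) | [Li]c1c(OCOC)cc(OC)cc1OCOC | intermediate
4 | 2-iodo-5-methoxy-1,3-bis(methoxymethoxy)benzene | COCOc1cc(OC)cc(OCOC)c1I | intermediate
5 | [(2-iodo-5-methoxy-1,3-phenylene)bis(oxy)]bis(trimethylsilane) (formed in the flask) | COc1cc(O[Si](C)(C)C)c(I)c(O[Si](C)(C)C)c1 | intermediate
6 | 2-iodo-5-methoxybenzene-1,3-diol | COc1cc(O)c(I)c(O)c1 | intermediate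
7 | syringaldehyde | COc1cc(C=O)cc(OC)c1O | starting material
8 | 4-(benzyloxy)-3,5-dimethoxybenzaldehyde | COc1cc(C=O)cc(OC)c1OCc1ccccc1 | intermediate
9 | 4-(benzyloxy)-2-bromo-3,5-dimethoxybenzaldehyde | COc1cc(C=O)c(Br)c(OC)c1OCc1ccccc1 | intermediate
10 | 4-(benzyloxy)-2,3,5-trimethoxybenzaldehyde | COc1cc(C=O)c(OC)c(OC)c1OCc1ccccc1 | intermediate
11 | dimethyl (1-diazo-2-oxopropyl)phosphonate | CC(=O)C(=[N+]=[N-])P(=O)(OC)OC | starting material
12 | 4-(benzyloxy)-1-ethynyl-2,3,5-trimethoxybenzene | C#Cc1cc(OC)c(OCc2ccccc2)c(OC)c1OC | intermediate
13 | carbon monoxide | [C-]#[O+] | starting material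
14 | 3-[4-(benzyloxy)-2,3,5-trimethoxyphenyl]-1-(2,6-dihydroxy-4-methoxyphenyl)prop-2-yn-1-one (formed in the flask) | COc1cc(O)c(C(=O)C#Cc2cc(OC)c(OCc3ccccc3)c(OC)c2OC)c(O)c1 | intermediate
15 | (E)-3-[4-(benzyloxy)-2,3,5-trimethoxyphenyl]-3-(diethylamino)-1-(2,6-dihydroxy-4-methoxyphenyl)prop-2-en-1-one (formed in the flask; push–pull alkene, geometry of no consequence) | CCN(CC)/C(=C/C(=O)c1c(O)cc(OC)cc1O)c1cc(OC)c(OCc2ccccc2)c(OC)c1OC | intermediate
16 | 2-[4-(benzyloxy)-2,3,5-trimethoxyphenyl]-5-hydroxy-7-methoxy-4H-chromen-4-one | COc1cc(O)c2c(=O)cc(-c3cc(OC)c(OCc4ccccc4)c(OC)c3OC)oc2c1 | intermediate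
17 | 5-hydroxy-2-(4-hydroxy-2,3,5-trimethoxyphenyl)-7-methoxy-4H-chromen-4-one (achiral) | COc1cc(O)c2c(=O)cc(-c3cc(OC)c(O)c(OC)c3OC)oc2c1 | target

Total step count: 9 (three for ring A, four for ring B, two after the union).
Longest linear sequence: 6 steps, from 7 through 8, 9, 10, 12 and 16 to 17 (steps 4 to 9).

Steps most likely to fail

Step 8. Oxidative addition into the electron-rich, doubly ortho-substituted C–I bond may be slow. Hydrodeiodination, CO-free alkynylation or aminolysis of the acyl-palladium could then outrun the wanted sequence. The fallback gives up the CO-based construction and builds ring C by classical carbonyl chemistry. It sets out from 10 and comes back at 16.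
- Claisen–Schmidt condensation of 10 with bought 2',6'-dihydroxy-4'-methoxyacetophenone (CC(=O)c1c(O)cc(OC)cc1O) in KOH/EtOH should give (E)-3-[4-(benzyloxy)-2,3,5-trimethoxyphenyl]-1-(2,6-dihydroxy-4-methoxyphenyl)prop-2-en-1-one F1.
- F1 equilibrates with its oxa-Michael isomer (±)-2-[4-(benzyloxy)-2,3,5-trimethoxyphenyl]-5-hydroxy-7-methoxychroman-4-one F2.
- Heating the mixture with catalytic I2 in DMSO carries both through oxidative cyclisation and dehydrogenation to 16.

Step 2. Deprotonation may compete at the two CH positions flanked by one OMOM and the OMe. This would deliver iodine to the wrong carbon and in the end exchange the 5-OH/7-OMe pattern. The fallback replaces metalation by electrophilic substitution on the free phenol. It sets out from 1 and comes back at 6, so steps 1 to 3 fall away.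
- Compound 1 is iodinated with I2 and NaHCO3 in water–THF at 0 °C.
- Under these conditions resorcinol and 5-substituted resorcinols are known to take iodine between the two hydroxyls.
- The fallback makes no compound that the list does not already hold (entry F0).

Step 6. Hydrodebromination through copper hydride formed from methoxide, and hydride-transfer consumption of the aldehyde in hot methoxide, may erode the substitution. The fallback brings in the C2 oxygen through boron instead of a C–O coupling. It sets out from 9 and comes back at 10.
- Miyaura borylation (B2pin2, PdCl2(dppf), KOAc, dioxane, 90 °C) should give 4-(benzyloxy)-3,5-dimethoxy-2-(4,4,5,5-tetramethyl-1,3,2-dioxaborolan-2-yl)benzaldehyde F3.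
- Oxidation of the C–B bond with trimethylamine N-oxide in CH2Cl2 spares the aldehyde, whereas alkaline peroxide would invite a Dakin reaction. It gives 4-(benzyloxy)-2-hydroxy-3,5-dimethoxybenzaldehyde F4.
- O-methylation with MeI and K2CO3 in acetone returns 10.

Further compounds
F1 | step 8 | (E)-3-[4-(benzyloxy)-2,3,5-trimethoxyphenyl]-1-(2,6-dihydroxy-4-methoxyphenyl)prop-2-en-1-one | COc1cc(O)c(C(=O)/C=C/c2cc(OC)c(OCc3ccccc3)c(OC)c2OC)c(O)c1
F2 | step 8 | (±)-2-[4-(benzyloxy)-2,3,5-trimethoxyphenyl]-5-hydroxy-7-methoxychroman-4-one (racemic) | COc1cc(O)c2c(c1)OC(CC2=O)c1cc(OC)c(OCc3ccccc3)c(OC)c1OC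
F0 | step 2 | none | none
F3 | step 6 | 4-(benzyloxy)-3,5-dimethoxy-2-(4,4,5,5-tetramethyl-1,3,2-dioxaborolan-2-yl)benzaldehyde | COc1cc(C=O)c(B2OC(C)(C)C(C)(C)O2)c(OC)c1OCc1ccccc1
F4 | step 6 | 4-(benzyloxy)-2-hydroxy-3,5-dimethoxybenzaldehyde | COc1cc(C=O)c(O)c(OC)c1OCc1ccccc1
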